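**Plan**
- Retrosynthesis: the C8 hydroperoxide and cross-conjugated dienone are cut back to a ring-C phenol (1O2 adds para to the C12 OH); the C14 vinyl is cut to an aryl triflate; the arene is then cut at C9–C11 and C8–C14.
- Enabling feature: ring C (C8, C9, C11–C14) is a 4-hydroperoxycyclohexa-2,5-dienone, i.e. a masked phenol. Its C11(H)–C12(O)–C13(Me)–C14 edge is a squarate-derived 4-chloro-3-isopropoxy-2-methylcyclobutenone (C14 = carbonyl carbon), and C8=C9 is the only possible enol double bond of a ring-B cyclohexanone (C10 is quaternary).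
- Forward: ring B is made first. Ring C then arises by Pd coupling of the ring-B alkenylstannane with the chlorocyclobutenone, strain-driven 4π opening and 6π closure (four-membered ring enlarged by C8 and C9). OH-to-vinyl exchange at C14, unmasking of the C12 OH and photooxygenation follow.
- Stereochemistry: C5 comes from a Cu-catalysed asymmetric conjugate addition. C10 comes from a stereoconvergent imine Michael addition anti to the isopropenyl group. C8 comes from the ring-B conformation in the final 1O2 step.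

Key step: step 8

Remark: positions are given in cleistanthane numbering (ring B = C5–C10; ring C = C8, C9, C11–C14; C12 carries the carbonyl). Compounds 16 and 17 are used as racemates because their only stereocentre is erased in step 8.

**Step 1**
Reactants: 1 2-methylcyclohex-2-en-1-one; 2 isopropenylmagnesium bromide
Product: 4 (3S)-2-methyl-3-(prop-1-en-2-yl)cyclohexan-1-one (mixture of C2 epimers), via bromomagnesium enolate 3 (not isolated)
Conditions: 2 (1.2 equiv), Cu(OTf)2 (cat.), chiral NHC ligand (cat., enantiomer that gives 3S), Et2O, −30 °C; then 1 M HCl, 0 °C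
Reagents that add atoms: none
Why: Cu-catalysed asymmetric conjugate addition of a Grignard reagent to an α-substituted cyclic enone, in which the ligand sets C5 and the C2 epimer ratio is irrelevant because C2 is planarised in step 2.

**Step 2**
Reactants: 4 (3S)-2-methyl-3-(prop-1-en-2-yl)cyclohexan-1-one; 5 (R)-1-phenylethan-1-amine; 6 methyl acrylate
Product: 9 methyl 3-[(1R,6R)-1-methyl-2-oxo-6-(prop-1-en-2-yl)cyclohexyl]propanoate, via imine 7 (not isolated), via Michael-adduct imine 8 (not isolated)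
Conditions: 5 (1.1 equiv), toluene, 4 Å MS, reflux; then 6 (2 equiv), THF, hydroquinone (cat.), 45 °C; then 20% aq. AcOH, rt
Reagents that add atoms: water, O
Why: aza-ene-type Michael addition of the more substituted secondary enamine tautomer of a chiral imine (deracemising imine alkylation), regioselective for the tertiary α-carbon under neutral conditions; the acrylate should enter anti to the isopropenyl group, reinforced by the (R)-auxiliary, so that both C2 epimers of 4 converge on one C10 configuration.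

**Step 3**
Reactants: 9 methyl 3-[(1R,6R)-1-methyl-2-oxo-6-(prop-1-en-2-yl)cyclohexyl]propanoate
Product: 11 methyl 3-[(1R,6R)-1-methyl-6-(prop-1-en-2-yl)-2-{[(trifluoromethyl)sulfonyl]oxy}cyclohex-2-en-1-yl]propanoate, via potassium enolate 10 (not isolated)
Conditions: KHMDS (1.1 equiv), THF, −78 °C; then PhNTf2, −78 → 0 °C; aq. NH4Cl
Reagents that add atoms: N-phenylbis(trifluoromethanesulfonimide), O=S(=O)(N(c1ccccc1)S(=O)(=O)C(F)(F)F)C(F)(F)F
Why: kinetic enolate O-triflation, regiochemically unambiguous because C8 is the only enolisable ketone α-position, with the low temperature holding back intramolecular Claisen attack on the ester.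

**Step 4**
Reactants: 11 enol triflate
Product: 12 methyl 3-[(1R,6R)-1-methyl-6-(prop-1-en-2-yl)-2-(trimethylstannyl)cyclohex-2-en-1-yl]propanoate
Conditions: Me3SnSnMe3, Pd(PPh3)4 (cat.), LiCl, THF, 65 °C
Reagents that add atoms: hexamethylditin, C[Sn](C)(C)[Sn](C)(C)C
Why: Pd-catalysed stannylation of an enol triflate with a distannane (Stille-type), the small Me3Sn group being chosen to ease transmetalation next to the quaternary carbon in step 8.

**Step 5**
Reactants: 13 diisopropyl squarate (3,4-diisopropoxycyclobut-3-ene-1,2-dione)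
Product: 15 3-isopropoxy-4-methylcyclobut-3-ene-1,2-dione, via 4-hydroxycyclobutenone adduct 14 (not isolated)
Conditions: MeLi, THF, −78 °C; then 12 M HCl, CH2Cl2, rt
Reagents that add atoms: methyllithium, [Li]C
Why: 1,2-addition of an organolithium to a squarate ester followed by acid-mediated 1,3-transposition with loss of isopropanol (standard squarate chemistry).

**Step 6**
Reactants: 15 3-isopropoxy-4-methylcyclobut-3-ene-1,2-dione
Product: 16 4-hydroxy-3-isopropoxy-2-methylcyclobut-2-en-1-one (racemic)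
Conditions: LiAlH(OtBu)3, THF, −78 °C; then H2O
Reagents that add atoms: none
Why: hydride should add to the ketone-like carbonyl rather than to the vinylogous-ester carbonyl, the same regiochemistry that carbon nucleophiles show with this class of dione.

**Step 7**
Reactants: 16 4-hydroxy-3-isopropoxy-2-methylcyclobut-2-en-1-one
Product: 17 4-chloro-3-isopropoxy-2-methylcyclobut-2-en-1-one (racemic)
Conditions: PPh3, CCl4, CH2Cl2, 0 °C → rt
Reagents that add atoms: carbon tetrachloride, ClC(Cl)(Cl)Cl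
Why: Appel chlorination of a secondary allylic alcohol under neutral conditions; an SN2' isomer, if formed, would feed the same oxocyclobutenyl–palladium intermediate in step 8.

**Step 8**
Reactants: 12 ring-B alkenylstannane; 17 4-chloro-3-isopropoxy-2-methylcyclobut-2-en-1-one
Product: 21 methyl 3-[(1R,2R)-5-hydroxy-1,6-dimethyl-7-(propan-2-yloxy)-2-(prop-1-en-2-yl)-1,2,3,4-tetrahydronaphthalen-1-yl]propanoate, via 4-alkenylcyclobutenone 18 (not isolated), via dienylketene 19 (not isolated), via cyclohexa-2,4-dienone 20 (not isolated)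
Conditions: PdCl2(PhCN)2 (5 mol%), tri(2-furyl)phosphine (10 mol%), CuI (10 mol%), dioxane, 50 °C then 100 °C
Reagents that add atoms: none
Why: Pd(0) inserts into the C–Cl bond of 17, the alkenyl group is transferred from tin and reductive elimination gives 18; release of four-ring strain then drives thermal conrotatory 4π opening of the C14–C11 bond to dienylketene 19, whose ketene carbon C14 closes onto the ring-B alkene carbon C8 to give 20, and enolisation gives phenol 21. The closest known reaction type is the Pd-catalysed cross-coupling of 4-chlorocyclobutenones with alkenylstannanes with in situ ring expansion to phenols (Moore-type cyclobutenone benzannulation). Ring C is closed by a thermal disrotatory 6π electrocyclisation, the four cyclobutenone carbons C11–C14 being enlarged by the alkene carbons C8 and C9. No new stereocentre survives, since the CH of 18 and the C8–H of 20 are both erased on aromatisation and C5 and C10 are not touched. The step needs regiocontrol (OH on C14, Me on C13, OiPr on C12, H on C11), which is fixed by the substitution pattern of 17, by coupling at the less hindered CH terminus of the oxocyclobutenyl–palladium species and by reversible ring opening, only the ketene isomer with the ketene arm cis to the cyclohexenyl group being able to cyclise.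

**Step 9**
Reactants: 21 C14 phenol
Product: 22 methyl 3-[(1R,2R)-1,6-dimethyl-7-(propan-2-yloxy)-2-(prop-1-en-2-yl)-5-{[(trifluoromethyl)sulfonyl]oxy}-1,2,3,4-tetrahydronaphthalen-1-yl]propanoate
Conditions: Tf2O, pyridine, CH2Cl2, 0 °C
Reagents that add atoms: trifluoromethanesulfonic anhydride, O=S(=O)(OS(=O)(=O)C(F)(F)F)C(F)(F)F
Why: O-sulfonylation of the only free phenol (C14), the C12 oxygen remaining masked as its isopropyl ether.

**Step 10**
Reactants: 22 aryl triflate isopropyl ether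
Product: 23 methyl 3-[(1R,2R)-7-hydroxy-1,6-dimethyl-2-(prop-1-en-2-yl)-5-{[(trifluoromethyl)sulfonyl]oxy}-1,2,3,4-tetrahydronaphthalen-1-yl]propanoate
Conditions: BCl3 (1 M in CH2Cl2), CH2Cl2, −78 → 0 °C; then H2O
Reagents that add atoms: none
Why: Lewis-acid dealkylation selective for isopropyl aryl ethers, placed before the styrene is present; triflate, ester and isopropenyl group should survive at low temperature.

**Step 11**
Reactants: 23 phenol triflate
Product: 24 methyl 3-[(1R,2R)-5-ethenyl-7-hydroxy-1,6-dimethyl-2-(prop-1-en-2-yl)-1,2,3,4-tetrahydronaphthalen-1-yl]propanoate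
Conditions: tributyl(vinyl)stannane, Pd(PPh3)4 (cat.), LiCl, BHT (cat.), dioxane, 95 °C
Reagents that add atoms: tributyl(vinyl)stannane, C=C[Sn](CCCC)(CCCC)CCCC
Why: Stille coupling of an aryl triflate, which tolerates the free phenol, the ester and the isopropenyl group.

**Step 12**
Reactants: 24 vinyl phenol
Product: 25 trigonochinene C
Conditions: O2, tetraphenylporphyrin (cat.), visible light, CH2Cl2/MeOH, −20 °C
Reagents that add atoms: dioxygen, O=O
Why: sensitised photooxygenation of a para-alkylphenol, in which 1O2 adds at the para carbon C8 to give the 4-hydroperoxycyclohexa-2,5-dienone; attack should occur axially, anti to the pseudoaxial C7–H and on the face of the pseudoaxial C10 methyl, because this leads directly to the chair of ring B, and the electron-rich phenol is expected to react faster than the mono- and 1,1-disubstituted alkenes.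

**Compound list**
1 | 2-methylcyclohex-2-en-1-one | CC1=CCCCC1=O | starting material
2 | isopropenylmagnesium bromide | C=C(C)[Mg]Br | starting material
3 | bromomagnesium (3R)-2-methyl-3-(prop-1-en-2-yl)cyclohex-1-en-1-olate | Br[Mg]OC1=C(C)[C@@H](C(=C)C)CCC1 | intermediate
4 | (3S)-2-methyl-3-(prop-1-en-2-yl)cyclohexan-1-one (C2 epimers) | O=C1CCC[C@H](C(=C)C)C1C | intermediate
5 | (R)-1-phenylethan-1-amine | C[C@@H](N)c1ccccc1 | starting material
6 | methyl acrylate | C=CC(=O)OC | starting material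
7 | (3S)-2-methyl-N-[(1R)-1-phenylethyl]-3-(prop-1-en-2-yl)cyclohexan-1-imine | C[C@@H](N=C1CCC[C@H](C(=C)C)C1C)c1ccccc1 | intermediate
8 | methyl 3-[(1R,6R)-1-methyl-2-{[(1R)-1-phenylethyl]imino}-6-(prop-1-en-2-yl)cyclohexyl]propanoate | C[C@@H](N=C1CCC[C@H](C(=C)C)[C@@]1(C)CCC(=O)OC)c1ccccc1 | intermediate
9 | methyl 3-[(1R,6R)-1-methyl-2-oxo-6-(prop-1-en-2-yl)cyclohexyl]propanoate | O=C1CCC[C@H](C(=C)C)[C@@]1(C)CCC(=O)OC | intermediate
10 | potassium (5R,6R)-6-(3-methoxy-3-oxopropyl)-6-methyl-5-(prop-1-en-2-yl)cyclohex-1-en-1-olate | [K+].[O-]C1=CCC[C@H](C(=C)C)[C@@]1(C)CCC(=O)OC | intermediate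
11 | methyl 3-[(1R,6R)-1-methyl-6-(prop-1-en-2-yl)-2-{[(trifluoromethyl)sulfonyl]oxy}cyclohex-2-en-1-yl]propanoate | O=S(=O)(OC1=CCC[C@H](C(=C)C)[C@@]1(C)CCC(=O)OC)C(F)(F)F | intermediate
12 | methyl 3-[(1R,6R)-1-methyl-6-(prop-1-en-2-yl)-2-(trimethylstannyl)cyclohex-2-en-1-yl]propanoate | C[Sn](C)(C)C1=CCC[C@H](C(=C)C)[C@@]1(C)CCC(=O)OC | intermediate
13 | diisopropyl squarate | O=C1C(=O)C(OC(C)C)=C1OC(C)C | starting material
14 | 4-hydroxy-2,3-diisopropoxy-4-methylcyclobut-2-en-1-one | O=C1C(OC(C)C)=C(OC(C)C)C1(C)O | intermediate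
15 | 3-isopropoxy-4-methylcyclobut-3-ene-1,2-dione | O=C1C(=O)C(C)=C1OC(C)C | intermediate
16 | 4-hydroxy-3-isopropoxy-2-methylcyclobut-2-en-1-one (racemic) | O=C1C(C)=C(OC(C)C)C1O | intermediate
17 | 4-chloro-3-isopropoxy-2-methylcyclobut-2-en-1-one (racemic) | O=C1C(C)=C(OC(C)C)C1Cl | intermediate
18 | methyl 3-[(1R,6R)-1-methyl-2-[3-methyl-4-oxo-2-(propan-2-yloxy)cyclobut-2-en-1-yl]-6-(prop-1-en-2-yl)cyclohex-2-en-1-yl]propanoate (epimers at the cyclobutene CH) | O=C1C(C)=C(OC(C)C)C1C2=CCC[C@H](C(=C)C)[C@@]2(C)CCC(=O)OC | intermediate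
19 | methyl 3-[(1R,6R)-1-methyl-2-[(1E)-3-methyl-4-oxo-2-(propan-2-yloxy)buta-1,3-dien-1-yl]-6-(prop-1-en-2-yl)cyclohex-2-en-1-yl]propanoate | O=C=C(C)/C(OC(C)C)=C\C1=CCC[C@H](C(=C)C)[C@@]1(C)CCC(=O)OC | intermediate
20 | methyl 3-[(1R,2R)-1,6-dimethyl-5-oxo-7-(propan-2-yloxy)-2-(prop-1-en-2-yl)-1,2,3,4,4a,5-hexahydronaphthalen-1-yl]propanoate (4a epimers) | O=C1C(C)=C(OC(C)C)C=C2C1CC[C@H](C(=C)C)[C@@]2(C)CCC(=O)OC | intermediate
21 | methyl 3-[(1R,2R)-5-hydroxy-1,6-dimethyl-7-(propan-2-yloxy)-2-(prop-1-en-2-yl)-1,2,3,4-tetrahydronaphthalen-1-yl]propanoate | Oc1c(C)c(OC(C)C)cc2c1CC[C@H](C(=C)C)[C@@]2(C)CCC(=O)OC | intermediate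
22 | methyl 3-[(1R,2R)-1,6-dimethyl-7-(propan-2-yloxy)-2-(prop-1-en-2-yl)-5-{[(trifluoromethyl)sulfonyl]oxy}-1,2,3,4-tetrahydronaphthalen-1-yl]propanoate | O=S(=O)(Oc1c(C)c(OC(C)C)cc2c1CC[C@H](C(=C)C)[C@@]2(C)CCC(=O)OC)C(F)(F)F | intermediate
23 | methyl 3-[(1R,2R)-7-hydroxy-1,6-dimethyl-2-(prop-1-en-2-yl)-5-{[(trifluoromethyl)sulfonyl]oxy}-1,2,3,4-tetrahydronaphthalen-1-yl]propanoate | O=S(=O)(Oc1c(C)c(O)cc2c1CC[C@H](C(=C)C)[C@@]2(C)CCC(=O)OC)C(F)(F)F | intermediate
24 | methyl 3-[(1R,2R)-5-ethenyl-7-hydroxy-1,6-dimethyl-2-(prop-1-en-2-yl)-1,2,3,4-tetrahydronaphthalen-1-yl]propanoate | C=Cc1c(C)c(O)cc2c1CC[C@H](C(=C)C)[C@@]2(C)CCC(=O)OC | intermediate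
25 | trigonochinene C, methyl 3-[(1R,2R,4aR)-5-ethenyl-4a-hydroperoxy-1,6-dimethyl-7-oxo-2-(prop-1-en-2-yl)-1,2,3,4,4a,7-hexahydronaphthalen-1-yl]propanoate | C=CC1=C(C)C(=O)C=C2[C@]1(OO)CC[C@H](C(=C)C)[C@@]2(C)CCC(=O)OC | target

**Summary**
Total step count: 12. Longest linear sequence: 9 steps (steps 1–4 and 8–12); steps 5–7 form the three-step branch to 17.

**Steps most likely to fail**

Step 8. Transmetalation of the alkenylstannane, which sits next to the quaternary C10, may be too slow, so that 17 decomposes by ring opening or oligomerisation before coupling. The fallback sets out from 11 and comes back at 23. Carbonylative Stille coupling of 11 with tetramethyltin (CO, Pd(PPh3)4, LiCl) should give the methyl ketone methyl 3-[(1R,6R)-2-acetyl-1-methyl-6-(prop-1-en-2-yl)cyclohex-2-en-1-yl]propanoate F1. Detrifluoroacetylative diazo transfer (LiHMDS, CF3CO2CH2CF3; then MsN3, Et3N, H2O) should give the diazoketone methyl 3-[(1R,6R)-2-(2-diazoacetyl)-1-methyl-6-(prop-1-en-2-yl)cyclohex-2-en-1-yl]propanoate F2. Irradiation of F2 with triisopropyl(prop-1-yn-1-yloxy)silane F3 (made from ethyl acetate by ester homologation to the ynolate and O-silylation with TIPSOTf) should give, by photo-Wolff rearrangement and [2+2] addition, the silyloxy analogue of 18, methyl 3-[(1R,6R)-1-methyl-2-[3-methyl-4-oxo-2-(triisopropylsilyloxy)cyclobut-2-en-1-yl]-6-(prop-1-en-2-yl)cyclohex-2-en-1-yl]propanoate F4. On heating, F4 should undergo the same four-to-six ring expansion to the phenol methyl 3-[(1R,2R)-5-hydroxy-1,6-dimethyl-2-(prop-1-en-2-yl)-7-(triisopropylsilyloxy)-1,2,3,4-tetrahydronaphthalen-1-yl]propanoate F5 (Danheiser benzannulation). Triflation (Tf2O, pyridine) gives methyl 3-[(1R,2R)-1,6-dimethyl-2-(prop-1-en-2-yl)-7-(triisopropylsilyloxy)-5-{[(trifluoromethyl)sulfonyl]oxy}-1,2,3,4-tetrahydronaphthalen-1-yl]propanoate F6, and TBAF returns the route to 23, which makes step 10 unnecessary.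

Step 12. Oxygen may add to the wrong face of C8, because the pseudoaxial C10 methyl shields the face that is needed, and ene or [4+2] photooxygenation of the isopropenyl and styrene groups may compete. The fallback sets out from 23 and comes back at 25. Photooxygenation of 23 (O2, rose bengal, MeOH), with the vinyl group still absent, should give methyl 3-[(1R,2R,4aR)-4a-hydroperoxy-1,6-dimethyl-7-oxo-2-(prop-1-en-2-yl)-5-{[(trifluoromethyl)sulfonyl]oxy}-1,2,3,4,4a,7-hexahydronaphthalen-1-yl]propanoate F7. Protection with 2-methoxypropene and PPTS should give the peroxyketal methyl 3-[(1R,2R,4aR)-4a-[(2-methoxypropan-2-yl)peroxy]-1,6-dimethyl-7-oxo-2-(prop-1-en-2-yl)-5-{[(trifluoromethyl)sulfonyl]oxy}-1,2,3,4,4a,7-hexahydronaphthalen-1-yl]propanoate F8. Stille coupling of this β-triflyloxy enone with tributyl(vinyl)stannane (Pd2(dba)3, AsPh3, LiCl, rt) should give methyl 3-[(1R,2R,4aR)-5-ethenyl-4a-[(2-methoxypropan-2-yl)peroxy]-1,6-dimethyl-7-oxo-2-(prop-1-en-2-yl)-1,2,3,4,4a,7-hexahydronaphthalen-1-yl]propanoate F9. AcOH/THF/H2O then releases 25.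

Step 2. The neutral Michael addition may stall at the congested tetrasubstituted enamine, or proceed through the less substituted enamine at C8. The fallback sets out from 3 (formed from 1 and 2 as in step 1) and comes back at 9. Enolate 3 is alkylated in the flask with allyl iodide (DMPU, −30 → 0 °C), anti to the isopropenyl group, to give (2R,3R)-2-methyl-2-(prop-2-en-1-yl)-3-(prop-1-en-2-yl)cyclohexan-1-one F10. Hydroboration with disiamylborane, selective for the monosubstituted alkene, and NaBO3 oxidation should give (2R,3R)-2-(3-hydroxypropyl)-2-methyl-3-(prop-1-en-2-yl)cyclohexan-1-one F11. TEMPO/PhI(OAc)2 in aqueous MeCN should give 3-[(1R,6R)-1-methyl-2-oxo-6-(prop-1-en-2-yl)cyclohexyl]propanoic acid F12, and TMSCHN2 in MeOH gives 9.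

**Further compounds**
F1 | step 8 | methyl 3-[(1R,6R)-2-acetyl-1-methyl-6-(prop-1-en-2-yl)cyclohex-2-en-1-yl]propanoate | CC(=O)C1=CCC[C@H](C(=C)C)[C@@]1(C)CCC(=O)OC
F2 | step 8 | methyl 3-[(1R,6R)-2-(2-diazoacetyl)-1-methyl-6-(prop-1-en-2-yl)cyclohex-2-en-1-yl]propanoate | [N-]=[N+]=CC(=O)C1=CCC[C@H](C(=C)C)[C@@]1(C)CCC(=O)OC
F3 | step 8 | triisopropyl(prop-1-yn-1-yloxy)silane | CC#CO[Si](C(C)C)(C(C)C)C(C)C
F4 | step 8 | methyl 3-[(1R,6R)-1-methyl-2-[3-methyl-4-oxo-2-(triisopropylsilyloxy)cyclobut-2-en-1-yl]-6-(prop-1-en-2-yl)cyclohex-2-en-1-yl]propanoate | O=C1C(C)=C(O[Si](C(C)C)(C(C)C)C(C)C)C1C2=CCC[C@H](C(=C)C)[C@@]2(C)CCC(=O)OC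
F5 | step 8 | methyl 3-[(1R,2R)-5-hydroxy-1,6-dimethyl-2-(prop-1-en-2-yl)-7-(triisopropylsilyloxy)-1,2,3,4-tetrahydronaphthalen-1-yl]propanoate | Oc1c(C)c(O[Si](C(C)C)(C(C)C)C(C)C)cc2c1CC[C@H](C(=C)C)[C@@]2(C)CCC(=O)OC
F6 | step 8 | methyl 3-[(1R,2R)-1,6-dimethyl-2-(prop-1-en-2-yl)-7-(triisopropylsilyloxy)-5-{[(trifluoromethyl)sulfonyl]oxy}-1,2,3,4-tetrahydronaphthalen-1-yl]propanoate | O=S(=O)(Oc1c(C)c(O[Si](C(C)C)(C(C)C)C(C)C)cc2c1CC[C@H](C(=C)C)[C@@]2(C)CCC(=O)OC)C(F)(F)F
F7 | step 12 | methyl 3-[(1R,2R,4aR)-4a-hydroperoxy-1,6-dimethyl-7-oxo-2-(prop-1-en-2-yl)-5-{[(trifluoromethyl)sulfonyl]oxy}-1,2,3,4,4a,7-hexahydronaphthalen-1-yl]propanoate | O=S(=O)(OC1=C(C)C(=O)C=C2[C@]1(OO)CC[C@H](C(=C)C)[C@@]2(C)CCC(=O)OC)C(F)(F)F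
F8 | step 12 | methyl 3-[(1R,2R,4aR)-4a-[(2-methoxypropan-2-yl)peroxy]-1,6-dimethyl-7-oxo-2-(prop-1-en-2-yl)-5-{[(trifluoromethyl)sulfonyl]oxy}-1,2,3,4,4a,7-hexahydronaphthalen-1-yl]propanoate | O=S(=O)(OC1=C(C)C(=O)C=C2[C@]1(OOC(C)(C)OC)CC[C@H](C(=C)C)[C@@]2(C)CCC(=O)OC)C(F)(F)F
F9 | step 12 | methyl 3-[(1R,2R,4aR)-5-ethenyl-4a-[(2-methoxypropan-2-yl)peroxy]-1,6-dimethyl-7-oxo-2-(prop-1-en-2-yl)-1,2,3,4,4a,7-hexahydronaphthalen-1-yl]propanoate | C=CC1=C(C)C(=O)C=C2[C@]1(OOC(C)(C)OC)CC[C@H](C(=C)C)[C@@]2(C)CCC(=O)OC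
F10 | step 2 | (2R,3R)-2-methyl-2-(prop-2-en-1-yl)-3-(prop-1-en-2-yl)cyclohexan-1-one | O=C1CCC[C@H](C(=C)C)[C@@]1(C)CC=C
F11 | step 2 | (2R,3R)-2-(3-hydroxypropyl)-2-methyl-3-(prop-1-en-2-yl)cyclohexan-1-one | O=C1CCC[C@H](C(=C)C)[C@@]1(C)CCCO
F12 | step 2 | 3-[(1R,6R)-1-methyl-2-oxo-6-(prop-1-en-2-yl)cyclohexyl]propanoic acid | O=C1CCC[C@H](C(=C)C)[C@@]1(C)CCC(=O)O
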